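## Analysis of the target

- The target is a linear flavan-3-ol trimer, epirobinetinidol-(4β→8)-epirobinetinidol-(4α→8)-epicatechin. Three 2-arylchroman units (rings A and C, each with a pendant ring B) are joined by two C–C bonds from C4 of ring C of one unit to C8 of ring A of the next.
- There are eight stereocenters. C2 and C3 are R in all three units (2,3-cis). C4 of the top unit is R (aryl on the β face, trans to O3). C4 of the middle unit is S (aryl on the α face, cis to O3 and to the C2 aryl group, an all-cis triad).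
- The top and middle units are the same monomer, 5-deoxy-epigallocatechin, and differ only at C4. Their rings A are resorcinol-type (C5 bears hydrogen); ring A of the bottom unit is phloroglucinol-type.
- Sensitive features: twelve phenols (pyrogallol and catechol rings, oxidised in air and base), benzylic C2–O1 ethers, and two doubly benzylic interflavanyl bonds that acid cleaves.
- Two things make the synthesis hard. The middle C4–C8 bond has the configuration opposite to what arene attack on a 2,3-cis flavan-4-yl cation gives. And C8 of a 5-deoxy ring A (between O1 and O7) is a weak nucleophile that loses to C6.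
- The route is built on the peri pair C4 (ring C) / C5 (ring A) of the two upper units. The C5 oxygen that the target lacks is kept as a traceless handle with three jobs:
  - as a tert-butyl carbonate beside the C4 carbonyl of the middle unit, it triggers a three-component, stereoconvergent union (aryl anion onto C4, o-quinone methide across C5–C4a–C4, hydride onto C4) that makes the all-cis C4–C8 bond;
  - as a free phenol, it turns C8 of the middle ring A into a phloroglucinol-type nucleophile for the second interflavanyl bond;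
  - as a triflate, it is removed in the final hydrogenolysis.

## Retrosynthetic reasoning

**22 ⇒ 21.** The two C5–H bonds of the upper rings A and all fifteen O–H bonds are traced back to two aryl triflates and fifteen benzyl ethers. One hydrogenolysis then has to unmask the polyphenol and delete both auxiliary oxygens. The deoxygenation is placed last so that both upper rings A stay oxygenated at C5 while the skeleton is assembled.

**21 ⇒ 20 ⇒ 17 + 9.** The C4(top)–C8(middle) bond is cut. In the forward sense it is a Friedel–Crafts alkylation of 17 by the flavan-4-yl cation from 9. Arene attack on a 2,3-cis cation from the β face is exactly what the top unit needs. In 17 the middle ring A still carries O5, so C8 is para to an oxygen and is the usual reactive site. In 9 the triflate on C5 switches off ring A as a nucleophile, so the electrophile cannot self-condense.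

**17 ⇒ 13 + 7 (key disconnection).** The C4(middle)–C8(bottom) bond is cut with reversed polarity: C8 of the bottom unit as an aryl anion (14, from 13) and C4 of the middle unit as a carbonyl carbon (7). The forward step forms this bond and then places hydrogen on C4 from the β face. The incoming group at C4 is therefore hydride and not the arene, which pushes the aryl group to the α face. This is done in one operation through o-quinone methide 16, triggered by the carbonate on the peri O5, so both C4 epimers of the adduct converge.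

**7 and 9 ⇒ 6 ⇒ 5 ⇒ 3 ⇒ 1.** Both upper units come from one ketone, 6. The two C4 configurations of the target arise from the order in which hydride and arene are added to this carbon: hydride then arene for the top unit (through 9), arene then hydride for the middle unit (through 7). The carbonyl at C4 also solves the second problem: it is the only handle that tells O5 from O7, by chelation in 5. Ketone 5 is reached by benzylic oxidation of 3, itself the perbenzyl ether of commercial 1, which supplies C2 and C3 of both upper units.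

**13 ⇒ 10.** The bottom unit is commercial 10. Its phloroglucinol-type ring A is brominated at C8 after perbenzylation, which supplies the aryl anion precursor.

## Alternatives that were turned down

**Alternative 1:** the textbook route.
- Disconnection: both C4–C8 bonds by Friedel–Crafts alkylation with flavan-4-yl cations.
- Forward key step: Lewis acid ionisation of a C4-activated 5-deoxy monomer A1 and capture by 12, then a second ionisation of A1 and capture by the resulting dimer.
- Turned down because:
  - arene attack on a 2,3-cis cation is always from the β face, so the middle unit would come out 4β, the C4 epimer of the target;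
  - in the second coupling the middle ring A is resorcinol-type, where C8 is activated only by two ortho oxygens and flanked by both, so C6 of that ring and C6 of the bottom ring win and the connectivity is wrong;
  - A1 carries the same ring A and self-condenses, and blocking groups cost the steps the route would save.

**Alternative 2:** a ring-forming cascade.
- Disconnection: both upper rings C (O1–C2 and C3–C4 bonds, twice) by a twofold hetero-Diels–Alder reaction.
- Forward key step: the bis(o-hydroxybenzhydrol) A2 is ionised to two o-quinone methides, which are trapped by two equivalents of the (Z)-enol acetate A3. This would close two rings and set six stereocenters at once.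
- Turned down because:
  - A3 carries two donors of opposite polarisation (acetoxy and trialkoxyphenyl), so flavan versus isoflavan regiochemistry is not secured;
  - an endo cycloaddition of a Z-alkene gives the all-cis triad in both rings, while the top ring needs 3,4-trans;
  - the absolute configuration of six new centers would depend on the remote bottom unit or on a catalyst that must override it twice.

**Alternative 3:** two anionic unions.
- Disconnection: both interflavanyl bonds by aryllithium-to-ketone addition.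
- Forward key step: 14 adds to bromo ketone A4; bromine–lithium exchange on the adduct and addition to a second molecule of A4; then a twofold ionic hydrogenation.
- Turned down because:
  - hydride enters both cations from the β face, so both aryl groups end up α, right for the middle unit and wrong for the top;
  - A4 is hard to make: bromination of a 5-deoxy ring A goes to C6, and a bromine placed at the phloroglucinol stage would not survive palladium-mediated removal of O5;
  - halogen–metal exchange between 14 and A4 competes with carbonyl addition.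

Key step: step 12

Remark: (−)-epigallocatechin and (−)-epicatechin are taken as commercial single enantiomers; they supply all C2 and C3 centers, and both C4 centers are then set by substrate control.

## Steps

Step 1
Reactants: 1 (−)-epigallocatechin
Product: 2 5,7,3',4',5'-penta-O-benzyl-(−)-epigallocatechin
Conditions: BnBr (5.5 equiv), K2CO3, degassed DMF, Ar, −10 °C → rt
Reagents that add atoms: benzyl bromide BrCc1ccccc1
Why: Williamson etherification: carbonate deprotonates only the five phenols, so the secondary 3-OH stays free; low temperature and exclusion of air should spare the pyrogallol ring and C2.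

Step 2
Reactants: 2 5,7,3',4',5'-penta-O-benzyl-(−)-epigallocatechin
Product: 3 3,5,7,3',4',5'-hexa-O-benzyl-(−)-epigallocatechin
Conditions: NaH, BnBr, Bu4NI (cat.), DMF, 0 °C → rt
Reagents that add atoms: benzyl bromide BrCc1ccccc1
Why: Williamson etherification of the sodium alkoxide; with every phenol capped there is no quinone methide pathway by which C2 could epimerise.

Step 3
Reactants: 3 3,5,7,3',4',5'-hexa-O-benzyl-(−)-epigallocatechin
Product: 4 (2R,3R,4S)-3,5,7-tris(benzyloxy)-2-[3,4,5-tris(benzyloxy)phenyl]chroman-4-ol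
Conditions: DDQ (2.2 equiv), CH2Cl2/H2O (18:1), rt
Reagents that add atoms: water O
Why: DDQ benzylic oxidation: hydride abstraction from C4 gives a cation stabilised by O1, O5 and O7 of ring A, which water captures from the β face, anti to the axial 3-OBn; this center is erased in step 4.

Step 4
Reactants: 4 (2R,3R,4S)-3,5,7-tris(benzyloxy)-2-[3,4,5-tris(benzyloxy)phenyl]chroman-4-ol
Product: 5 (2R,3S)-3,5,7-tris(benzyloxy)-2-[3,4,5-tris(benzyloxy)phenyl]chroman-4-one
Conditions: Dess–Martin periodinane, CH2Cl2, rt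
Reagents that add atoms: none
Why: Dess–Martin oxidation of the secondary benzylic alcohol under non-basic conditions, so that C3, now α to the carbonyl, should keep its cis relation to C2.

Step 5
Reactants: 5 (2R,3S)-3,5,7-tris(benzyloxy)-2-[3,4,5-tris(benzyloxy)phenyl]chroman-4-one
Product: 6 (2R,3S)-3,7-bis(benzyloxy)-5-hydroxy-2-[3,4,5-tris(benzyloxy)phenyl]chroman-4-one
Conditions: BCl3 (1.05 equiv), CH2Cl2, −78 °C; then H2O
Reagents that add atoms: none
Why: Chelation-controlled ether cleavage: boron bridges the C4 carbonyl and the peri O5 in a six-membered chelate, so only this benzyl group leaves as benzyl chloride; this is where O5 is told apart from O7.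

Step 6
Reactants: 6 (2R,3S)-3,7-bis(benzyloxy)-5-hydroxy-2-[3,4,5-tris(benzyloxy)phenyl]chroman-4-one
Product: 7 (2R,3S)-3,7-bis(benzyloxy)-4-oxo-2-[3,4,5-tris(benzyloxy)phenyl]chroman-5-yl tert-butyl carbonate
Conditions: Boc2O, i-Pr2NEt, DMAP (cat.), CH2Cl2, 0 °C → rt
Reagents that add atoms: di-tert-butyl dicarbonate CC(C)(C)OC(=O)OC(=O)OC(C)(C)C
Why: DMAP-catalysed O-acylation of the hydrogen-bonded phenol under conditions too mild to enolise the cis ketone; the carbonate is the trigger of the key step.

Step 7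
Reactants: 6 (2R,3S)-3,7-bis(benzyloxy)-5-hydroxy-2-[3,4,5-tris(benzyloxy)phenyl]chroman-4-one
Product: 8 (2R,3S)-3,7-bis(benzyloxy)-4-oxo-2-[3,4,5-tris(benzyloxy)phenyl]chroman-5-yl trifluoromethanesulfonate
Conditions: Tf2O, pyridine, CH2Cl2, −20 → 0 °C
Reagents that add atoms: trifluoromethanesulfonic anhydride O=S(=O)(OS(=O)(=O)C(F)(F)F)C(F)(F)F
Why: Sulfonylation of the phenol; the triflate marks C5 of the future top unit for hydrogenolysis and makes its ring A too electron-poor to act as a nucleophile in step 13.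

Step 8
Reactants: 8 (2R,3S)-3,7-bis(benzyloxy)-4-oxo-2-[3,4,5-tris(benzyloxy)phenyl]chroman-5-yl trifluoromethanesulfonate
Product: 9 (2R,3R,4R)-3,7-bis(benzyloxy)-4-hydroxy-2-[3,4,5-tris(benzyloxy)phenyl]chroman-5-yl trifluoromethanesulfonate
Conditions: NaBH4, THF/MeOH, −20 → 0 °C
Reagents that add atoms: none
Why: Borohydride reduction of the aryl ketone; hydride should add anti to the axial 3-OBn to give mainly the 4α-alcohol, but the configuration at C4 does not matter because this carbon is ionised in step 13.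

Step 9
Reactants: 10 (−)-epicatechin
Product: 11 5,7,3',4'-tetra-O-benzyl-(−)-epicatechin
Conditions: BnBr (4.4 equiv), K2CO3, degassed DMF, Ar, 0 °C → rt
Reagents that add atoms: benzyl bromide BrCc1ccccc1
Why: Williamson etherification of the four phenols only, as in step 1.

Step 10
Reactants: 11 5,7,3',4'-tetra-O-benzyl-(−)-epicatechin
Product: 12 3,5,7,3',4'-penta-O-benzyl-(−)-epicatechin
Conditions: NaH, BnBr, Bu4NI (cat.), DMF, 0 °C → rt
Reagents that add atoms: benzyl bromide BrCc1ccccc1
Why: Williamson etherification of the 3-alkoxide, as in step 2; a benzyl ether at O3 survives the organolithium step and leaves in the final hydrogenolysis.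

Step 11
Reactants: 12 3,5,7,3',4'-penta-O-benzyl-(−)-epicatechin
Product: 13 8-bromo-3,5,7,3',4'-penta-O-benzyl-(−)-epicatechin
Conditions: NBS (1.0 equiv), CH2Cl2, −40 → 0 °C
Reagents that add atoms: N-bromosuccinimide O=C1CCC(=O)N1Br
Why: Electrophilic aromatic bromination of the phloroglucinol-type ring A; of its two free positions C8 (between O7 and the ring oxygen O1) is less hindered than C6 (between two benzyl ethers) and is the usual site of monobromination in benzylated flavan-3-ols.

Step 12
Reactants: 13 8-bromo-3,5,7,3',4'-penta-O-benzyl-(−)-epicatechin; 7 (2R,3S)-3,7-bis(benzyloxy)-4-oxo-2-[3,4,5-tris(benzyloxy)phenyl]chroman-5-yl tert-butyl carbonate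
Product: 17 [3,7,3',4',5'-penta-O-benzyl-epigallocatechin]-(4α→8)-[3,5,7,3',4'-penta-O-benzyl-epicatechin] with free 5-OH on the upper unit, via aryllithium 14 (not isolated), via lithium alkoxide 15 (not isolated), via o-quinone methide 16 (not isolated)
Conditions: 13, t-BuLi (2.0 equiv), THF, −78 °C; then 7, −78 °C; then LiBH4 (THF), −78 → 0 °C; H2O
Reagents that add atoms: none
Why: Bromine–lithium exchange gives 14, which adds to the C4 carbonyl of 7; the tertiary alkoxide 15 (either C4 epimer) takes the tert-butoxycarbonyl group from the peri O5 through a six-membered transition state, and the freed phenoxide expels tert-butyl carbonate from C4 to give o-quinone methide 16, in which C4 is planar; LiBH4 then delivers hydride to C4 in a 1,4 sense and ring A rearomatises. The closest known reaction type is the three-component o-quinone methide relay of o-(tert-butoxycarbonyloxy)aryl aldehydes and ketones, in which an organolithium adds first and a second nucleophile, hydride included, adds to the quinone methide. No ring is closed; the step forms the C4(middle)–C8(bottom) bond and the C4 stereocenter of the middle unit. That center is set by substrate control: in 16 the C2 aryl group is pseudo-equatorial and the cis 3-OBn group pseudo-axial on the α face (allylic strain with the C4 aryl group reinforces this), so hydride should enter C4 from the β face, anti to the C3–O bond, and leave the bottom unit on the α face, cis to O3 and to the C2 aryl group (all-cis, 4S). The step is stereoconvergent, because both epimers of 15 pass through the same planar 16. Carbonyl addition has to beat enolisation of 7 and attack at the carbonate, which the low temperature and the hindered tert-butyl carbonate should secure. Tautomerisation of 16 to a flav-3-ene is disfavoured because H3 lies on the side of C4 remote from O5 and hydride is present before the mixture is warmed.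

Step 13
Reactants: 17 [3,7,3',4',5'-penta-O-benzyl-epigallocatechin]-(4α→8)-[3,5,7,3',4'-penta-O-benzyl-epicatechin] with free 5-OH on the upper unit; 9 (2R,3R,4R)-3,7-bis(benzyloxy)-4-hydroxy-2-[3,4,5-tris(benzyloxy)phenyl]chroman-5-yl trifluoromethanesulfonate
Product: 20 protected trimer (4β→8)(4α→8) with 5-OTf on the top unit and free 5-OH on the middle unit, via silyl ether 18 (not isolated), via silylated trimer 19 (not isolated)
Conditions: 17, N,O-bis(trimethylsilyl)acetamide (1.2 equiv), CH2Cl2, rt; then 9 (1.2 equiv), Me3SiOTf (0.3 equiv), −78 → −30 °C; citric acid, MeOH/H2O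
Reagents that add atoms: none
Why: Friedel–Crafts alkylation by a flavan-4-yl cation, the standard interflavanyl bond construction: the cation from 9 is attacked on the β face, anti to the axial 3-OBn, which sets the 3,4-trans (4β) center of the top unit. In 18 the silyloxy group on C5 keeps the middle ring A phloroglucinol-type, so C8 (para to O5, next to the small ring oxygen O1) should react in preference to C6 (between two bulky ethers) and to C6 of the bottom ring; the triflate-bearing ring A of 9 cannot compete, which rules out self-condensation. The aryl silyl ether is cleaved on work-up.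

Step 14
Reactants: 20 protected trimer with 5-OTf on the top unit and free 5-OH on the middle unit
Product: 21 protected trimer bis(triflate) (5-OTf on the top and middle units)
Conditions: Tf2O, pyridine, CH2Cl2, 0 °C
Reagents that add atoms: trifluoromethanesulfonic anhydride O=S(=O)(OS(=O)(=O)C(F)(F)F)C(F)(F)F
Why: Sulfonylation of the only free hydroxyl group, which turns the second auxiliary oxygen into a leaving group for hydrogenolysis.

Step 15
Reactants: 21 protected trimer bis(triflate)
Product: 22 epirobinetinidol-(4β→8)-epirobinetinidol-(4α→8)-epicatechin (CNP0115797.2)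
Conditions: H2 (1–4 atm), Pd(OH)2/C, Et3N (2.2 equiv), THF/MeOH, rt
Reagents that add atoms: none
Why: Catalytic hydrogenolysis: both aryl triflates should be reduced to C–H, with Et3N consumed as it takes up the triflic acid so that no free amine remains to slow the catalyst, and the fifteen benzyl ethers are cleaved to toluene. No stereocenter is touched, and the medium stays buffered so the interflavanyl bonds are not exposed to acid.

## Compound list

1 | (−)-epigallocatechin, (2R,3R)-2-(3,4,5-trihydroxyphenyl)chromane-3,5,7-triol | Oc1cc(O)c2c(c1)O[C@H](c1cc(O)c(O)c(O)c1)[C@H](O)C2 | starting material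
2 | 5,7,3',4',5'-penta-O-benzyl-(−)-epigallocatechin | c3ccccc3COc1cc(OCc3ccccc3)c2c(c1)O[C@H](c1cc(OCc3ccccc3)c(OCc3ccccc3)c(OCc3ccccc3)c1)[C@H](O)C2 | intermediate
3 | 3,5,7,3',4',5'-hexa-O-benzyl-(−)-epigallocatechin | c3ccccc3COc1cc(OCc3ccccc3)c2c(c1)O[C@H](c1cc(OCc3ccccc3)c(OCc3ccccc3)c(OCc3ccccc3)c1)[C@H](OCc3ccccc3)C2 | intermediate
4 | (2R,3R,4S)-3,5,7-tris(benzyloxy)-2-[3,4,5-tris(benzyloxy)phenyl]chroman-4-ol (4β-OH) | c3ccccc3COc1cc(OCc3ccccc3)c2c(c1)O[C@H](c1cc(OCc3ccccc3)c(OCc3ccccc3)c(OCc3ccccc3)c1)[C@H](OCc3ccccc3)[C@H]2O | intermediate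
5 | (2R,3S)-3,5,7-tris(benzyloxy)-2-[3,4,5-tris(benzyloxy)phenyl]chroman-4-one (2,3-cis) | c3ccccc3COc1cc(OCc3ccccc3)c2c(c1)O[C@H](c1cc(OCc3ccccc3)c(OCc3ccccc3)c(OCc3ccccc3)c1)[C@H](OCc3ccccc3)C2=O | intermediate
6 | (2R,3S)-3,7-bis(benzyloxy)-5-hydroxy-2-[3,4,5-tris(benzyloxy)phenyl]chroman-4-one | c3ccccc3COc1cc(O)c2c(c1)O[C@H](c1cc(OCc3ccccc3)c(OCc3ccccc3)c(OCc3ccccc3)c1)[C@H](OCc3ccccc3)C2=O | intermediate
7 | (2R,3S)-3,7-bis(benzyloxy)-4-oxo-2-[3,4,5-tris(benzyloxy)phenyl]chroman-5-yl tert-butyl carbonate | c3ccccc3COc1cc(OC(=O)OC(C)(C)C)c2c(c1)O[C@H](c1cc(OCc3ccccc3)c(OCc3ccccc3)c(OCc3ccccc3)c1)[C@H](OCc3ccccc3)C2=O | intermediate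
8 | (2R,3S)-3,7-bis(benzyloxy)-4-oxo-2-[3,4,5-tris(benzyloxy)phenyl]chroman-5-yl trifluoromethanesulfonate | c3ccccc3COc1cc(OS(=O)(=O)C(F)(F)F)c2c(c1)O[C@H](c1cc(OCc3ccccc3)c(OCc3ccccc3)c(OCc3ccccc3)c1)[C@H](OCc3ccccc3)C2=O | intermediate
9 | (2R,3R,4R)-3,7-bis(benzyloxy)-4-hydroxy-2-[3,4,5-tris(benzyloxy)phenyl]chroman-5-yl trifluoromethanesulfonate (4α-OH) | c3ccccc3COc1cc(OS(=O)(=O)C(F)(F)F)c2c(c1)O[C@H](c1cc(OCc3ccccc3)c(OCc3ccccc3)c(OCc3ccccc3)c1)[C@H](OCc3ccccc3)[C@@H]2O | intermediate
10 | (−)-epicatechin, (2R,3R)-2-(3,4-dihydroxyphenyl)chromane-3,5,7-triol | Oc1cc(O)c2c(c1)O[C@H](c1ccc(O)c(O)c1)[C@H](O)C2 | starting material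
11 | 5,7,3',4'-tetra-O-benzyl-(−)-epicatechin | c3ccccc3COc1cc(OCc3ccccc3)c2c(c1)O[C@H](c1ccc(OCc3ccccc3)c(OCc3ccccc3)c1)[C@H](O)C2 | intermediate
12 | 3,5,7,3',4'-penta-O-benzyl-(−)-epicatechin | c3ccccc3COc1cc(OCc3ccccc3)c2c(c1)O[C@H](c1ccc(OCc3ccccc3)c(OCc3ccccc3)c1)[C@H](OCc3ccccc3)C2 | intermediate
13 | 8-bromo-3,5,7,3',4'-penta-O-benzyl-(−)-epicatechin | c3ccccc3COc1cc(OCc3ccccc3)c2c(c1Br)O[C@H](c1ccc(OCc3ccccc3)c(OCc3ccccc3)c1)[C@H](OCc3ccccc3)C2 | intermediate
14 | 8-lithio-3,5,7,3',4'-penta-O-benzyl-(−)-epicatechin | c3ccccc3COc1cc(OCc3ccccc3)c2c(c1[Li])O[C@H](c1ccc(OCc3ccccc3)c(OCc3ccccc3)c1)[C@H](OCc3ccccc3)C2 | intermediate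
15 | lithium alkoxide from addition of 14 to C4 of 7 (both C4 epimers) | c3ccccc3COc1cc(OC(=O)OC(C)(C)C)c2c(c1)O[C@H](c1cc(OCc3ccccc3)c(OCc3ccccc3)c(OCc3ccccc3)c1)[C@H](OCc3ccccc3)C2(O[Li])c1c(OCc3ccccc3)cc(OCc3ccccc3)c2c1O[C@H](c1ccc(OCc3ccccc3)c(OCc3ccccc3)c1)[C@H](OCc3ccccc3)C2 | intermediate
16 | o-quinone methide: (2R,3R)-3,7-bis(benzyloxy)-4-(penta-O-benzylepicatechin-8-yl)-2-[3,4,5-tris(benzyloxy)phenyl]-2,3-dihydro-5H-chromen-5-one | O=C1C=C(OCc3ccccc3)C=C2O[C@H](c4cc(OCc3ccccc3)c(OCc3ccccc3)c(OCc3ccccc3)c4)[C@H](OCc3ccccc3)C(c5c(OCc3ccccc3)cc(OCc3ccccc3)c6c5O[C@H](c7ccc(OCc3ccccc3)c(OCc3ccccc3)c7)[C@H](OCc3ccccc3)C6)=C12 | intermediate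
17 | [3,7,3',4',5'-penta-O-benzyl-epigallocatechin]-(4α→8)-[3,5,7,3',4'-penta-O-benzyl-epicatechin], 5-OH of the upper unit free | c3ccccc3COc1cc(O)c2c(c1)O[C@H](c1cc(OCc3ccccc3)c(OCc3ccccc3)c(OCc3ccccc3)c1)[C@H](OCc3ccccc3)[C@@H]2c1c(OCc3ccccc3)cc(OCc3ccccc3)c2c1O[C@H](c1ccc(OCc3ccccc3)c(OCc3ccccc3)c1)[C@H](OCc3ccccc3)C2 | intermediate
18 | 5-O-trimethylsilyl ether of 17 | c3ccccc3COc1cc(O[Si](C)(C)C)c2c(c1)O[C@H](c1cc(OCc3ccccc3)c(OCc3ccccc3)c(OCc3ccccc3)c1)[C@H](OCc3ccccc3)[C@@H]2c1c(OCc3ccccc3)cc(OCc3ccccc3)c2c1O[C@H](c1ccc(OCc3ccccc3)c(OCc3ccccc3)c1)[C@H](OCc3ccccc3)C2 | intermediate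
19 | silylated trimer: top unit 5-OTf, middle unit 5-OSiMe3, (4β→8)(4α→8) | c3ccccc3COc1cc(OS(=O)(=O)C(F)(F)F)c2c(c1)O[C@H](c1cc(OCc3ccccc3)c(OCc3ccccc3)c(OCc3ccccc3)c1)[C@H](OCc3ccccc3)[C@H]2c1c(OCc3ccccc3)cc(O[Si](C)(C)C)c2c1O[C@H](c1cc(OCc3ccccc3)c(OCc3ccccc3)c(OCc3ccccc3)c1)[C@H](OCc3ccccc3)[C@@H]2c1c(OCc3ccccc3)cc(OCc3ccccc3)c2c1O[C@H](c1ccc(OCc3ccccc3)c(OCc3ccccc3)c1)[C@H](OCc3ccccc3)C2 | intermediate
20 | protected trimer: top unit 5-OTf, middle unit 5-OH, fifteen benzyl ethers, (4β→8)(4α→8) | c3ccccc3COc1cc(OS(=O)(=O)C(F)(F)F)c2c(c1)O[C@H](c1cc(OCc3ccccc3)c(OCc3ccccc3)c(OCc3ccccc3)c1)[C@H](OCc3ccccc3)[C@H]2c1c(OCc3ccccc3)cc(O)c2c1O[C@H](c1cc(OCc3ccccc3)c(OCc3ccccc3)c(OCc3ccccc3)c1)[C@H](OCc3ccccc3)[C@@H]2c1c(OCc3ccccc3)cc(OCc3ccccc3)c2c1O[C@H](c1ccc(OCc3ccccc3)c(OCc3ccccc3)c1)[C@H](OCc3ccccc3)C2 | intermediate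
21 | protected trimer bis(triflate): 5-OTf on the top and middle units | c3ccccc3COc1cc(OS(=O)(=O)C(F)(F)F)c2c(c1)O[C@H](c1cc(OCc3ccccc3)c(OCc3ccccc3)c(OCc3ccccc3)c1)[C@H](OCc3ccccc3)[C@H]2c1c(OCc3ccccc3)cc(OS(=O)(=O)C(F)(F)F)c2c1O[C@H](c1cc(OCc3ccccc3)c(OCc3ccccc3)c(OCc3ccccc3)c1)[C@H](OCc3ccccc3)[C@@H]2c1c(OCc3ccccc3)cc(OCc3ccccc3)c2c1O[C@H](c1ccc(OCc3ccccc3)c(OCc3ccccc3)c1)[C@H](OCc3ccccc3)C2 | intermediate
22 | epirobinetinidol-(4β→8)-epirobinetinidol-(4α→8)-epicatechin; top unit 2R,3R,4R, middle unit 2R,3R,4S, bottom unit 2R,3R | Oc1ccc2c(c1)O[C@H](c1cc(O)c(O)c(O)c1)[C@H](O)[C@H]2c1c(O)ccc2c1O[C@H](c1cc(O)c(O)c(O)c1)[C@H](O)[C@@H]2c1c(O)cc(O)c2c1O[C@H](c1ccc(O)c(O)c1)[C@H](O)C2 | target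

## Step count and risk

Total step count: 15. Longest linear sequence: 10 steps (1 → 2 → 3 → 4 → 5 → 6 → 7 → 17 → 20 → 21 → 22, steps 1–6 and 12–15).

Steps least certain to work:

**Step 12 (key step).**
- What may go wrong: the hindered aryllithium may enolise the ketone instead of adding to it; or, after addition, the anionic relay may stall or leak, through incomplete carbonate transfer and elimination or base-induced isomerisation of the quinone methide before hydride capture, so that facial control at C4 is lost.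
- Fallback (from 13 and 7, back at 17): the aryllithium is added to 7 at −78 °C and the mixture is quenched cold with acetic acid, so that the tertiary carbinol F1 is isolated (C4 epimers; the carbonate may sit on O5 or O4). F1 is then treated with CF3CO2H and Bu3SnH in CH2Cl2 at −78 → 0 °C (ionic hydrogenation). The acid removes the carbonate and ionises C4 to the diaryl-stabilised cation, which takes hydride from the β face for the same steric reason, and 17 is reached.

**Step 13.**
- What may go wrong: the triflate-bearing carbinol may ionise slowly, so that alkylation at C6 of either phloroglucinol-type ring and acid scission of the existing 4α→8 bond compete with the wanted attack at C8.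
- Fallback (from 9, back at 22): the triflate is removed before the coupling. Reduction of 9 with Pd(OAc)2/dppp, HCO2H and Et3N in DMF at 60 °C gives the more easily ionised 5-deoxy carbinol F2. F2 is condensed with 18 (made from 17 as in step 13) at lower temperature to give the silylated trimer F3 and, after the same work-up, the trimer phenol F4. Triflation as in step 14 gives the monotriflate F5, and hydrogenolysis as in step 15 gives 22.

**Step 15.**
- What may go wrong: the two hindered aryl triflates may be reduced incompletely, or the amine may slow benzyl ether cleavage, leaving partly deprotected mixtures.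
- Fallback (from 21, back at 22): both triflates are first reduced in solution with Pd(OAc)2/dppp, HCO2H and Et3N in DMF at 60 °C to the pentadeca-O-benzyl trimer F6. F6 is then hydrogenolysed over Pd(OH)2/C without amine to give 22.

**Step 1.**
- What may go wrong: oxidation of the pyrogallol ring, C-benzylation of ring A and base-induced epimerisation at C2 during perbenzylation of the free polyphenol.
- Fallback (from 1, back at 3): 1 is peracetylated (Ac2O, pyridine) to the air-stable hexa-O-acetyl-epigallocatechin F7. F7 is converted in one flask into 3 by in situ deacetylation–benzylation (NaH, BnBr, DMF, a controlled amount of water), so the free phenoxides never accumulate.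

## Further compounds

F1 | step 12 | tertiary carbinol from 14 and 7, drawn as the O5 carbonate (C4 epimers) | c3ccccc3COc1cc(OC(=O)OC(C)(C)C)c2c(c1)O[C@H](c1cc(OCc3ccccc3)c(OCc3ccccc3)c(OCc3ccccc3)c1)[C@H](OCc3ccccc3)C2(O)c1c(OCc3ccccc3)cc(OCc3ccccc3)c2c1O[C@H](c1ccc(OCc3ccccc3)c(OCc3ccccc3)c1)[C@H](OCc3ccccc3)C2
F2 | step 13 | (2R,3R,4R)-3,7-bis(benzyloxy)-2-[3,4,5-tris(benzyloxy)phenyl]chroman-4-ol | c3ccccc3COc1ccc2c(c1)O[C@H](c1cc(OCc3ccccc3)c(OCc3ccccc3)c(OCc3ccccc3)c1)[C@H](OCc3ccccc3)[C@@H]2O
F3 | step 13 | silylated trimer: top unit 5-H, middle unit 5-OSiMe3 | c3ccccc3COc1ccc2c(c1)O[C@H](c1cc(OCc3ccccc3)c(OCc3ccccc3)c(OCc3ccccc3)c1)[C@H](OCc3ccccc3)[C@H]2c1c(OCc3ccccc3)cc(O[Si](C)(C)C)c2c1O[C@H](c1cc(OCc3ccccc3)c(OCc3ccccc3)c(OCc3ccccc3)c1)[C@H](OCc3ccccc3)[C@@H]2c1c(OCc3ccccc3)cc(OCc3ccccc3)c2c1O[C@H](c1ccc(OCc3ccccc3)c(OCc3ccccc3)c1)[C@H](OCc3ccccc3)C2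
F4 | step 13 | trimer phenol: top unit 5-H, middle unit 5-OH | c3ccccc3COc1ccc2c(c1)O[C@H](c1cc(OCc3ccccc3)c(OCc3ccccc3)c(OCc3ccccc3)c1)[C@H](OCc3ccccc3)[C@H]2c1c(OCc3ccccc3)cc(O)c2c1O[C@H](c1cc(OCc3ccccc3)c(OCc3ccccc3)c(OCc3ccccc3)c1)[C@H](OCc3ccccc3)[C@@H]2c1c(OCc3ccccc3)cc(OCc3ccccc3)c2c1O[C@H](c1ccc(OCc3ccccc3)c(OCc3ccccc3)c1)[C@H](OCc3ccccc3)C2
F5 | step 13 | trimer monotriflate: top unit 5-H, middle unit 5-OTf | c3ccccc3COc1ccc2c(c1)O[C@H](c1cc(OCc3ccccc3)c(OCc3ccccc3)c(OCc3ccccc3)c1)[C@H](OCc3ccccc3)[C@H]2c1c(OCc3ccccc3)cc(OS(=O)(=O)C(F)(F)F)c2c1O[C@H](c1cc(OCc3ccccc3)c(OCc3ccccc3)c(OCc3ccccc3)c1)[C@H](OCc3ccccc3)[C@@H]2c1c(OCc3ccccc3)cc(OCc3ccccc3)c2c1O[C@H](c1ccc(OCc3ccccc3)c(OCc3ccccc3)c1)[C@H](OCc3ccccc3)C2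
F6 | step 15 | pentadeca-O-benzyl ether of the target | c3ccccc3COc1ccc2c(c1)O[C@H](c1cc(OCc3ccccc3)c(OCc3ccccc3)c(OCc3ccccc3)c1)[C@H](OCc3ccccc3)[C@H]2c1c(OCc3ccccc3)ccc2c1O[C@H](c1cc(OCc3ccccc3)c(OCc3ccccc3)c(OCc3ccccc3)c1)[C@H](OCc3ccccc3)[C@@H]2c1c(OCc3ccccc3)cc(OCc3ccccc3)c2c1O[C@H](c1ccc(OCc3ccccc3)c(OCc3ccccc3)c1)[C@H](OCc3ccccc3)C2
F7 | step 1 | 3,5,7,3',4',5'-hexa-O-acetyl-(−)-epigallocatechin | CC(=O)Oc1cc(OC(C)=O)c2c(c1)O[C@H](c1cc(OC(C)=O)c(OC(C)=O)c(OC(C)=O)c1)[C@H](OC(C)=O)C2
A1 | alternative 1 | (2R,3R,4S)-3,7-bis(benzyloxy)-2-[3,4,5-tris(benzyloxy)phenyl]chroman-4-ol (4β-OH, 5-deoxy electrophile) | c3ccccc3COc1ccc2c(c1)O[C@H](c1cc(OCc3ccccc3)c(OCc3ccccc3)c(OCc3ccccc3)c1)[C@H](OCc3ccccc3)[C@H]2O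
A2 | alternative 2 | 8-{[4-(benzyloxy)-3-{[4-(benzyloxy)-2-hydroxyphenyl](hydroxy)methyl}-2-hydroxyphenyl](hydroxy)methyl}-3,5,7,3',4'-penta-O-benzylepicatechin (carbinol epimers) | OC(c1ccc(OCc3ccccc3)cc1O)c1c(OCc3ccccc3)ccc(C(O)c2c(OCc3ccccc3)cc(OCc3ccccc3)c4c2O[C@H](c2ccc(OCc3ccccc3)c(OCc3ccccc3)c2)[C@H](OCc3ccccc3)C4)c1O
A3 | alternative 2 | (Z)-2-[3,4,5-tris(benzyloxy)phenyl]ethenyl acetate | CC(=O)O/C=C\c1cc(OCc3ccccc3)c(OCc3ccccc3)c(OCc3ccccc3)c1
A4 | alternative 3 | (2R,3S)-3,7-bis(benzyloxy)-8-bromo-2-[3,4,5-tris(benzyloxy)phenyl]chroman-4-one | c3ccccc3COc1ccc2c(c1Br)O[C@H](c1cc(OCc3ccccc3)c(OCc3ccccc3)c(OCc3ccccc3)c1)[C@H](OCc3ccccc3)C2=O
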